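**Assumption:** Kanzonol C has no stereocentres, so "single enantiomer" is taken to mean the single (E)-enone isomer drawn; the only stereo-element to control is the E C=C.

## Retrosynthetic overview

- Both C-prenyl bonds are disconnected last: a twofold aromatic Claisen rearrangement of the 4,4'-bis(1,1-dimethylallyl) ether of the parent chalcone.
- The bis-ether comes from the unprotected trihydroxychalcone (isoliquiritigenin) by Pd-catalysed "reverse" O-prenylation; the chelated 2'-OH is left free.
- The chalcone is cut at the C(=O)–Cα bond, not the aldol C=C bond: Rh-catalysed, OH-directed hydroacylation of 4-ethynylphenol by 2,4-dihydroxybenzaldehyde, which sets the E-alkene by syn addition.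
- No rings are formed; both arenes are purchased. No protecting groups are used.

## Route

**Step 1**
Reactants: 1, 2,4-dihydroxybenzaldehyde; 2, 4-ethynylphenol
Product: 3, (E)-1-(2,4-dihydroxyphenyl)-3-(4-hydroxyphenyl)prop-2-en-1-one (isoliquiritigenin)
Conditions: [RhCl(cod)]2 (2.5 mol%), dppf (5 mol%), Na2CO3 (5 mol%), PhMe/1,4-dioxane, 100 °C, Ar; 2 (1.3 equiv) added slowly
Reagents that add atoms: none
Why: Chelation-assisted Rh(I) intermolecular alkyne hydroacylation by a salicylaldehyde: the 2-OH binds Rh and directs insertion into the aldehyde C–H bond (the chelate suppresses decarbonylation), and syn addition of H and acyl with the acyl going to the unhindered terminal alkyne carbon gives the linear (E)-enone.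

**Step 2**
Reactants: 4, 2-methylbut-3-en-2-ol; 5, di-tert-butyl dicarbonate (Boc2O)
Product: 6, tert-butyl (2-methylbut-3-en-2-yl) carbonate
Conditions: n-BuLi, THF, 0 °C; then Boc2O, 0 °C → rt
Reagents that add atoms: Boc2O (compound 5), CC(C)(C)OC(=O)OC(=O)OC(C)(C)C
Why: O-acylation of the tertiary lithium alkoxide with Boc2O gives the mixed carbonate (alkoxycarbonylation); no stereocentre is involved.

**Step 3**
Reactants: 3, isoliquiritigenin; 6, tert-butyl (2-methylbut-3-en-2-yl) carbonate (2.3 equiv)
Product: 7, (E)-1-[2-hydroxy-4-(2-methylbut-3-en-2-yloxy)phenyl]-3-[4-(2-methylbut-3-en-2-yloxy)phenyl]prop-2-en-1-one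
Conditions: Pd(PPh3)4 (5 mol%), THF, 0 °C, about 1 h, quench cold
Reagents that add atoms: compound 6, C=CC(C)(C)OC(=O)OC(C)(C)C (delivers two C5H9 units; CO2 and t-BuOH are lost)
Why: Pd-catalysed decarboxylative Tsuji–Trost O-allylation: the phenoxides attack the more substituted terminus of the 1,1-dimethylallyl–Pd cation under kinetic control at 0 °C to give the tertiary ethers, while the 2'-OH, hydrogen-bonded to the ketone and least acidic, stays free; the enone is untouched.

**Step 4**
Reactants: 7, the bis(1,1-dimethylallyl) ether
Product: 8, Kanzonol C, (E)-1-[2,4-dihydroxy-3-(3-methylbut-2-enyl)phenyl]-3-[4-hydroxy-3-(3-methylbut-2-enyl)phenyl]prop-2-en-1-one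
Conditions: degassed o-xylene (0.02 M), BHT (cat.), 130 °C, sealed tube, dark, 4–8 h
Reagents that add atoms: none
Why: Twofold aromatic Claisen ([3,3]) rearrangement then tautomerisation converts each O–CMe2–CH=CH2 into an ortho CH2–CH=CMe2 group; the B ring has equivalent ortho positions, and the A ring should react at C3' because the chelated 2'-hydroxyaryl ketone fixes more double-bond character in C3'–C4' (as 4-allyloxy-2-hydroxyaryl ketones give 3-allyl products), with the E-enone unaffected under neutral thermal conditions.

## Compound list

1 | 2,4-dihydroxybenzaldehyde | O=Cc1ccc(O)cc1O | starting material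
2 | 4-ethynylphenol | C#Cc1ccc(O)cc1 | starting material
3 | (E)-1-(2,4-dihydroxyphenyl)-3-(4-hydroxyphenyl)prop-2-en-1-one (isoliquiritigenin) | O=C(/C=C/c1ccc(O)cc1)c1ccc(O)cc1O | intermediate
4 | 2-methylbut-3-en-2-ol | C=CC(C)(C)O | starting material
5 | di-tert-butyl dicarbonate | CC(C)(C)OC(=O)OC(=O)OC(C)(C)C | starting material
6 | tert-butyl (2-methylbut-3-en-2-yl) carbonate | C=CC(C)(C)OC(=O)OC(C)(C)C | intermediate (reagent)
7 | (E)-1-[2-hydroxy-4-(2-methylbut-3-en-2-yloxy)phenyl]-3-[4-(2-methylbut-3-en-2-yloxy)phenyl]prop-2-en-1-one | C=CC(C)(C)Oc1ccc(/C=C/C(=O)c2ccc(OC(C)(C)C=C)cc2O)cc1 | intermediate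
8 | Kanzonol C | CC(C)=CCc1cc(/C=C/C(=O)c2ccc(O)c(CC=C(C)C)c2O)ccc1O | target

## Summary

Total steps: 4 (three on the main line plus one reagent preparation).
Longest linear sequence: 3 steps (1 → 3 → 7 → 8).

Steps most likely to fail:

1. **Step 1 (Rh hydroacylation).** The reaction class is known, but its regiochemistry with terminal alkynes depends on the alkyne substituent. For this aryl alkyne the branched 2-aryl enone could compete, as could alkyne oligomerisation or interference from the free 4-OH. Fallback: make 3 by BF3·OEt2 Friedel–Crafts C-acylation of resorcinol with 3-(4-hydroxyphenyl)propanoic acid to the dihydrochalcone, then DDQ dehydrogenation via the B-ring p-quinone methide (still non-aldol).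

2. **Step 4 (double Claisen).** The A ring could give the C5' regioisomer, and heat could cause chromane or flavanone cyclisation. Fallback: install the A-ring prenyl before the union, where regiochemistry is unambiguous. Lithiate 1,3-bis(methoxymethoxy)benzene at C2 and prenylate with Cu/prenyl bromide, then ortho-lithiate, formylate and remove MOM to give 2,4-dihydroxy-3-prenylbenzaldehyde. Couple this by hydroacylation with 4-ethynyl-2-prenylphenol.

3. **Step 3 (Pd O-reverse-prenylation).** Linear prenyl ether, over-alkylation at 2'-OH or C-allylation could occur. Fallback: Cu-catalysed O-alkylation with 3-chloro-3-methylbut-1-yne (CuCl2 cat., DBU, MeCN) to the bis(1,1-dimethylpropargyl) ether, then Lindlar/quinoline semihydrogenation to 7.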